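**Retrosynthetic overview**
- The (3R)-isoflavan comes from 7,2'-dihydroxy-5,4'-dimethoxy-3'-prenylisoflavone by one enantioselective hydride cascade (C2=C3, then C4=O, then C4–O through a quinone methide/pterocarpan pair). This copies isoflavone reductase, vestitone reductase and pterocarpan reductase, and it sets C-3.
- The 3'-prenyl group comes from an aromatic Claisen shift of a 2'-O-(1,1-dimethylallyl) ether. That ether is made from the 2'-O-(1,1-dimethylpropargyl) ether, which is the only protecting group in the route.
- Ring C of the isoflavone comes from an unprotected 2'-hydroxychalcone in one oxidative operation: O–C-beta closure in the flavanone sense, 2→3 aryl shift, loss of water (the chalcone isomerase / isoflavone synthase / dehydratase order).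
- The chalcone comes from a Claisen–Schmidt union of 2',4'-dihydroxy-6'-methoxyacetophenone (ring A) with O-propargylated 2-hydroxy-4-methoxybenzaldehyde (ring B).
- Ring order: rings A and B are bought. Ring C forms in the oxidative step. A transient dihydrofuran ring (pterocarpan) closes and reopens in the last step.

Assumption: the stereocentre written in the SMILES is read as (3R), the configuration of the natural vestitol-type isoflavans.

**Step 1**
Reactants: 1 2-hydroxy-4-methoxybenzaldehyde; 2 3-chloro-3-methylbut-1-yne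
Product: 3 4-methoxy-2-[(2-methylbut-3-yn-2-yl)oxy]benzaldehyde
Conditions: 2 (2.5 equiv), K2CO3 (2 equiv), KI (10 mol %), CuI (5 mol %), DMF, 60 °C, 16 h
Reagents that add atoms: none
Why: Copper-catalysed propargylic O-alkylation, in which the tertiary chloride reacts through a copper acetylide/allenylidene that the phenoxide captures at the tertiary carbon (no SN2 needed), the aldehyde is inert, and the ether later serves both as the sole protecting group of the ring B phenol and as the source of the prenyl carbons; no stereocentre is formed.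

**Step 2**
Reactants: 3 4-methoxy-2-[(2-methylbut-3-yn-2-yl)oxy]benzaldehyde; 4 1-(2,4-dihydroxy-6-methoxyphenyl)ethanone
Product: 5 (E)-1-(2,4-dihydroxy-6-methoxyphenyl)-3-{4-methoxy-2-[(2-methylbut-3-yn-2-yl)oxy]phenyl}prop-2-en-1-one
Conditions: KOH (50 % aq., 12 equiv), EtOH, 0 °C to rt, 48 h; then cold 1 M HCl to pH 5
Reagents that add atoms: none
Why: Claisen–Schmidt aldol condensation, in which concentrated hydroxide still enolises the methyl ketone of the bis-phenoxide, the non-enolisable aldehyde can only be the acceptor, E1cB loss of water gives the conjugated E-enone, strong base holds the product as the open chalcone phenoxide, and the ether has no propargylic hydrogen to isomerise; no stereocentre is formed.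

**Step 3**
Reactants: 5 (E)-1-(2,4-dihydroxy-6-methoxyphenyl)-3-{4-methoxy-2-[(2-methylbut-3-yn-2-yl)oxy]phenyl}prop-2-en-1-one
Product: 8 7-hydroxy-5-methoxy-3-{4-methoxy-2-[(2-methylbut-3-yn-2-yl)oxy]phenyl}-4H-chromen-4-one, via 3-phenyliodonioflavanone tosylate 6 (not isolated), via 2-hydroxyisoflavanone 7 (not isolated)
Conditions: PhI(OH)OTs (1.1 equiv, added in portions), MeCN, 0 °C to rt, 3 h; aq. NaHCO3/Na2S2O3 quench
Reagents that add atoms: none
Why: Proposed new method: the electrophilic trivalent iodine of PhI(OH)OTs adds to C-alpha of the enone (the ortho and para oxygen donors of ring B polarise the alkene), the chelated 2'-OH closes ring C at the benzylic C-beta by anti addition to give the trans flavanone 6, a ring flip puts the electron-rich aryl group antiperiplanar to the phenyliodonio leaving group so that it shifts from C-2 to C-3 through a phenonium ion, water captures the C-2 oxocarbenium ion to give 7 and the TsOH formed dehydrates 7 to the chromone, while ring A is deactivated by its acyl group and the inductively deactivated terminal alkyne reacts far more slowly; the closest known reaction types are the PhI(OH)OTs-induced 2,3-aryl shift of preformed flavanones to isoflavones and the oxidative 1,2-aryl rearrangement of 2'-hydroxychalcones in methanol with Tl(NO3)3 or PhI(OAc)2, and the stereocentres of 6 and 7 vanish in 8.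

**Step 4**
Reactants: 8 7-hydroxy-5-methoxy-3-{4-methoxy-2-[(2-methylbut-3-yn-2-yl)oxy]phenyl}-4H-chromen-4-one
Product: 10 7-hydroxy-3-[2-hydroxy-4-methoxy-3-(3-methylbut-2-en-1-yl)phenyl]-5-methoxy-4H-chromen-4-one, via 1,1-dimethylallyl ether 9 (not isolated)
Conditions: H2 (1 atm), Pd/CaCO3 poisoned with Pb(OAc)2 (5 wt %), quinoline, DMF, rt, until 1 equiv H2 is taken up; filter; filtrate at 120 °C, 4 h
Reagents that add atoms: none
Why: Lindlar semihydrogenation stops the terminal alkyne at the alkene without touching the chromone, and the tertiary allyl aryl ether then undergoes an aromatic Claisen [3,3] rearrangement (accelerated by the gem-dimethyl group) to the only free ortho carbon, C-3', with allyl inversion, so the 1,1-dimethylallyl group arrives as a prenyl group and tautomerisation frees the 2'-OH; no stereocentre is formed.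

**Step 5**
Reactants: 10 7-hydroxy-3-[2-hydroxy-4-methoxy-3-(3-methylbut-2-en-1-yl)phenyl]-5-methoxy-4H-chromen-4-one
Product: 15 (3R)-7,2'-dihydroxy-5,4'-dimethoxy-3'-prenylisoflavan, via racemic isoflavanone 11 (not isolated), via cis-isoflavan-4-ol 12 (not isolated), via para-quinone methide 13 (not isolated), via pterocarpan 14 (not isolated)
Conditions: RuCl[(R,R)-TsDPEN](p-cymene) (5 mol %), HCO2H/Et3N 5:2 (excess), EtOAc, degassed, 45 °C for 24 h, then 60 °C until 14 is consumed
Reagents that add atoms: none
Why: Noyori–Ikariya asymmetric transfer hydrogenation run as a domino, in which Ru–H adds 1,4 to the chromone to give 11, Et3N racemises 11 quickly so that dynamic kinetic resolution by the (R,R) catalyst reduces only the 3R ketone from the face anti to the aryl group to the cis (3R,4R) alcohol 12 (this sets C-3), the 4-OH (para to the free 7-OH, ortho to 5-OMe and O-1) leaves as water to give quinone methide 13, the 2'-OH caps 13 reversibly as the cis-fused pterocarpan 14, and Ru–H/formate drains 13 irreversibly by 1,6-hydride addition at C-4 without touching C-3, while the isolated prenyl alkene is inert to this polar hydride transfer and the buffered medium is too weakly acidic to cyclise it onto the phenol.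

**Compound list**
1 | 2-hydroxy-4-methoxybenzaldehyde | COc1ccc(C=O)c(O)c1 | starting material
2 | 3-chloro-3-methylbut-1-yne | C#CC(C)(C)Cl | starting material
3 | 4-methoxy-2-[(2-methylbut-3-yn-2-yl)oxy]benzaldehyde | COc1ccc(C=O)c(OC(C)(C)C#C)c1 | intermediate
4 | 1-(2,4-dihydroxy-6-methoxyphenyl)ethanone (2',4'-dihydroxy-6'-methoxyacetophenone) | CC(=O)c1c(O)cc(O)cc1OC | starting material
5 | (E)-1-(2,4-dihydroxy-6-methoxyphenyl)-3-{4-methoxy-2-[(2-methylbut-3-yn-2-yl)oxy]phenyl}prop-2-en-1-one (chalcone) | COc1ccc(/C=C/C(=O)c2c(O)cc(O)cc2OC)c(OC(C)(C)C#C)c1 | intermediate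
6 | (±)-trans-[7-hydroxy-5-methoxy-2-{4-methoxy-2-[(2-methylbut-3-yn-2-yl)oxy]phenyl}-4-oxochroman-3-yl](phenyl)iodonium tosylate (one enantiomer drawn) | O=C1c2c(OC)cc(O)cc2O[C@@H](c2ccc(OC)cc2OC(C)(C)C#C)[C@@H]1[I+]c1ccccc1.Cc1ccc(cc1)S(=O)(=O)[O-] | intermediate
7 | (±)-2,7-dihydroxy-5-methoxy-3-{4-methoxy-2-[(2-methylbut-3-yn-2-yl)oxy]phenyl}chroman-4-one (2-hydroxyisoflavanone, mixture of C-2 epimers) | O=C1c2c(OC)cc(O)cc2OC(O)C1c1ccc(OC)cc1OC(C)(C)C#C | intermediate
8 | 7-hydroxy-5-methoxy-3-{4-methoxy-2-[(2-methylbut-3-yn-2-yl)oxy]phenyl}-4H-chromen-4-one | COc1ccc(c(OC(C)(C)C#C)c1)C1=COc2cc(O)cc(OC)c2C1=O | intermediate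
9 | 7-hydroxy-5-methoxy-3-{4-methoxy-2-[(2-methylbut-3-en-2-yl)oxy]phenyl}-4H-chromen-4-one | COc1ccc(c(OC(C)(C)C=C)c1)C1=COc2cc(O)cc(OC)c2C1=O | intermediate
10 | 7-hydroxy-3-[2-hydroxy-4-methoxy-3-(3-methylbut-2-en-1-yl)phenyl]-5-methoxy-4H-chromen-4-one | COc1ccc(c(O)c1CC=C(C)C)C1=COc2cc(O)cc(OC)c2C1=O | intermediate
11 | (±)-7-hydroxy-3-[2-hydroxy-4-methoxy-3-(3-methylbut-2-en-1-yl)phenyl]-5-methoxychroman-4-one (isoflavanone, C-3 epimerises in the flask) | COc1ccc(c(O)c1CC=C(C)C)C1COc2cc(O)cc(OC)c2C1=O | intermediate
12 | (3R,4R)-3-[2-hydroxy-4-methoxy-3-(3-methylbut-2-en-1-yl)phenyl]-5-methoxychroman-4,7-diol (cis-isoflavan-4-ol) | COc1cc(O)cc2c1[C@H](O)[C@H](c1ccc(OC)c(CC=C(C)C)c1O)CO2 | intermediate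
13 | (3R)-3-[2-hydroxy-4-methoxy-3-(3-methylbut-2-en-1-yl)phenyl]-5-methoxy-2,3-dihydro-7H-chromen-7-one (para-quinone methide) | COC1=CC(=O)C=C2OC[C@@H](c3ccc(OC)c(CC=C(C)C)c3O)C=C12 | intermediate
14 | (6aR,11aR)-3-hydroxy-1,9-dimethoxy-10-(3-methylbut-2-en-1-yl)pterocarpan (cis-fused) | COc1cc(O)cc2c1[C@@H]3Oc4c(CC=C(C)C)c(OC)ccc4[C@@H]3CO2 | intermediate
15 | (3R)-3-[2-hydroxy-4-methoxy-3-(3-methylbut-2-en-1-yl)phenyl]-5-methoxychroman-7-ol | COc1cc(O)cc2c1C[C@H](c1ccc(OC)c(CC=C(C)C)c1O)CO2 | target

**Step count and risks**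
Total step count: 5. Longest linear sequence: 5 (1 → 3 → 5 → 8 → 10 → 15).

Step 3 is the most likely to fail. PhI(OH)OTs may attack the free ring A phenol or its open C–H positions, and the TsOH released may cleave the tertiary ether. The fallback sets out from chalcone 5 and comes back at isoflavone 8. Both phenols are acetylated (Ac2O, pyridine, rt) to give the chalcone diacetate F1. Tl(NO3)3·3H2O (1.1 equiv) in MeOH/HC(OMe)3 at rt then carries out the 1,2-aryl shift on the open chain, with methanol instead of the phenol as nucleophile, to give the racemic beta-keto dimethyl acetal F2. K2CO3 in MeOH takes off the acetates, and 1 M HCl in MeOH at 40 °C closes ring C with loss of methanol to give 8. In this version the ring closes after the shift rather than before it, and the oxidant (trivalent thallium) never meets a free phenol.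

Step 5 is second. The electron-rich 5-methoxy-7-hydroxychromone may accept hydride too slowly, or the cascade may rest at pterocarpan 14. The fallback sets out from isoflavone 10 and comes back at target 15.
- Ac2O/pyridine gives the isoflavone diacetate F3. Its chromone is more electrophilic, and its masked phenols allow neither quinone methide nor pterocarpan formation.
- The same RuCl[(R,R)-TsDPEN](p-cymene)/HCO2H/Et3N system then stops cleanly at the (3R,4R)-cis-isoflavan-4-ol diacetate F4.
- Ionic hydrogenation with Et3SiH/BF3·OEt2 in CH2Cl2 at −78 to −40 °C removes the 4-oxygen through the benzylic cation and gives the (3R)-isoflavan diacetate F5. The acetylated 2'-oxygen cannot add to the prenyl group.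
- K2CO3 in MeOH releases 15.

The single domino is thus replaced by discrete reduction, silane deoxygenation and deprotection.

Step 2 is third. The bis-phenoxide of 4 is a poor enolate precursor, and aldehyde 3 is hindered and electron-rich, so conversion may stall. The fallback sets out from 3 and 4 and comes back at intermediate 6, and so at 8. Pyrrolidine (1 equiv) in MeOH at 50 °C joins the two partners by an enamine/iminium aldol condensation followed by oxa-Michael closure. No polyanion is needed, and the product is the racemic flavanone F6 instead of the chalcone. PhI(OH)OTs in MeCN at 60 °C then attacks the enol of F6 anti to the 2-aryl group and gives the same 3-phenyliodonioflavanone 6, which rearranges to 8 as in step 3.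

**Further compounds**
F1 | step 3 | (E)-1-(2,4-diacetoxy-6-methoxyphenyl)-3-{4-methoxy-2-[(2-methylbut-3-yn-2-yl)oxy]phenyl}prop-2-en-1-one | COc1ccc(/C=C/C(=O)c2c(OC(C)=O)cc(OC(C)=O)cc2OC)c(OC(C)(C)C#C)c1
F2 | step 3 | (±)-1-(2,4-diacetoxy-6-methoxyphenyl)-3,3-dimethoxy-2-{4-methoxy-2-[(2-methylbut-3-yn-2-yl)oxy]phenyl}propan-1-one | COC(OC)C(c1ccc(OC)cc1OC(C)(C)C#C)C(=O)c1c(OC(C)=O)cc(OC(C)=O)cc1OC
F3 | step 5 | 7-acetoxy-3-[2-acetoxy-4-methoxy-3-(3-methylbut-2-en-1-yl)phenyl]-5-methoxy-4H-chromen-4-one | COc1ccc(c(OC(C)=O)c1CC=C(C)C)C1=COc2cc(OC(C)=O)cc(OC)c2C1=O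
F4 | step 5 | (3R,4R)-7-acetoxy-3-[2-acetoxy-4-methoxy-3-(3-methylbut-2-en-1-yl)phenyl]-5-methoxychroman-4-ol | COc1cc(OC(C)=O)cc2c1[C@H](O)[C@H](c1ccc(OC)c(CC=C(C)C)c1OC(C)=O)CO2
F5 | step 5 | (3R)-7-acetoxy-3-[2-acetoxy-4-methoxy-3-(3-methylbut-2-en-1-yl)phenyl]-5-methoxychroman | COc1cc(OC(C)=O)cc2c1C[C@H](c1ccc(OC)c(CC=C(C)C)c1OC(C)=O)CO2
F6 | step 2 | (±)-7-hydroxy-5-methoxy-2-{4-methoxy-2-[(2-methylbut-3-yn-2-yl)oxy]phenyl}chroman-4-one | O=C1CC(c2ccc(OC)cc2OC(C)(C)C#C)Oc2cc(O)cc(OC)c12
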